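**Plan**
1. Chain numbering is C1–C19, and ring O1/C2/C3/C4/C5 = O/C6/C7/C8/C9. The retrosynthesis cuts the C10 O–benzyl bond, then the C7–O(acyl) bond (Mitsunobu, inversion), and then takes C7–O back to C7–Si. It then cuts two ring bonds at once, C8–C9 (ring C4–C5) and O–C6 (ring O1–C2).
2. This leaves three pieces: (R)-2-(benzyloxy)undec-10-enal (C9–C19), (R)-3-(dimethylphenylsilyl)oct-1-ene (C1–C8) and tetradecanoic acid.
3. Enabling feature: ring C4 (C8) is a bare CH2 lying between the oxygenated ring C3 (C7) and ring C5 (C9), and C9 carries the exocyclic carbinol C10. O1–C5 is therefore the C=O of a chelating α-alkoxy aldehyde. C4–C3–C2 is an allylsilane whose silicon migrates onto C3, exactly where the oxygen is needed.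
4. Forward order: the allylsilane takes 2 steps and the aldehyde 3 steps. A formal (3+2) annulation joins them and closes the only ring, followed by Si→OH, Mitsunobu acylation and debenzylation.
5. Stereochemistry: C10 is bought (methyl (R)-glycidate) and the C–Si centre is set by copper catalysis. C9 is relayed from C10 by chelation, and C6 and C7 are relayed from the C–Si centre, all three in the annulation. The Mitsunobu reaction then inverts C7, installs the myristate and distinguishes the two hydroxyls.

Key step: step 6

Remark on the chemistry: in step 2 the ligand enantiomer is taken to be the one that delivers silicon to the alkene face leading to the (R)-allylsilane.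

**Step 1**
Reactants: 1 (E)-oct-2-en-1-ol
Product: 2 (E)-oct-2-en-1-yl diethyl phosphate
Conditions: ClP(O)(OEt)2, Et3N, DMAP (cat.), CH2Cl2, 0 °C → rt
Reagents that add atoms: diethyl chlorophosphate, CCOP(=O)(Cl)OCC
Why: O-phosphorylation of a primary allylic alcohol leaves the C–O bond and the E geometry untouched and provides the leaving group for a copper-catalysed SN2' substitution.

**Step 2**
Reactants: 2 (E)-oct-2-en-1-yl diethyl phosphate
Product: 3 (R)-dimethyl(oct-1-en-3-yl)(phenyl)silane
Conditions: PhMe2Si–Bpin, chiral NHC·CuCl (5 mol %), NaOMe, CH2Cl2, 0 °C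
Reagents that add atoms: (dimethylphenylsilyl)boronic acid pinacol ester, C[Si](C)(c1ccccc1)B1OC(C)(C)C(C)(C)O1
Why: In this copper-catalysed enantioselective allylic silylation, Cu–OMe and the Si–B reagent give a Cu–Si species that attacks the γ-carbon (SN2'), and the chiral NHC selects the alkene face and so sets the C–Si stereocentre (future C6) as R in the branched product.

**Step 3**
Reactants: 4 8-bromooct-1-ene; 5 methyl (R)-glycidate
Product: 7 methyl (R)-2-hydroxyundec-10-enoate, via oct-7-enylmagnesium bromide 6 (not isolated)
Conditions: Mg, THF, rt; then CuBr·SMe2 (20 mol %), 5, THF, −78 → −30 °C; aq NH4Cl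
Reagents that add atoms: none
Why: In this copper-catalysed Grignard opening of a terminal epoxide, the organocopper species attacks the unhindered CH2 of the glycidate faster than the ester at low temperature, so the purchased stereocentre (future C10) is not touched and stays R.

**Step 4**
Reactants: 7 methyl (R)-2-hydroxyundec-10-enoate
Product: 8 methyl (R)-2-(benzyloxy)undec-10-enoate
Conditions: BnBr, Ag2O, 4 Å MS, Et2O, rt, dark
Reagents that add atoms: benzyl bromide, BrCc1ccccc1
Why: Silver(I) oxide-mediated Williamson-type O-benzylation needs no free alkoxide or enolate, which makes it the standard way to benzylate an α-hydroxy ester without racemisation, and it installs the chelating ether required in step 6.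

**Step 5**
Reactants: 8 methyl (R)-2-(benzyloxy)undec-10-enoate
Product: 9 (R)-2-(benzyloxy)undec-10-enal
Conditions: DIBAL-H (1.1 equiv), CH2Cl2, −78 °C; aq Rochelle salt
Reagents that add atoms: none
Why: Partial DIBAL-H reduction of an α-alkoxy ester stops at the aldehyde because the chelated aluminium hemiacetal survives at −78 °C until the quench; the alkene is not hydroaluminated at this temperature, and 9 is used without chromatography to avoid epimerisation at C10.

**Step 6**
Reactants: 3 (R)-dimethyl(oct-1-en-3-yl)(phenyl)silane; 9 (R)-2-(benzyloxy)undec-10-enal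
Product: 11 {(2S,3R,5R)-5-[(1R)-1-(benzyloxy)dec-9-en-1-yl]-2-pentyloxolan-3-yl}dimethyl(phenyl)silane, via stannate-bound β-silyl cation 10 (not isolated)
Conditions: 9, SnCl4 (1.0 equiv), 4 Å MS, CH2Cl2, −78 °C; then 3 (1.2 equiv), −78 → −20 °C; aq NaHCO3
Reagents that add atoms: none
Why: SnCl4 ties the aldehyde oxygen and the benzyloxy oxygen of 9 into a five-membered chelate, the CH2 terminus (C8) of 3 attacks the carbonyl carbon (C9) anti to its own C–Si bond (anti-SE2'), and in the silicon-bridged β-silyl cation 10 the silyl group slips from C6 to C7 while the tin alkoxide oxygen closes on C6, so that C8–C9 and O–C6 form in one operation as a formal (3+2) union of a three-carbon allyl unit and a C=O. The closest known reaction type is the Lewis-acid-promoted [3+2] annulation of α-substituted allylsilanes with chelating α-benzyloxy aldehydes, the non-desilylative branch of the Hosomi–Sakurai reaction. The oxolane closes by C–O bond formation at the distal carbon of the bridged cation, formally 5-endo-tet (the 4-exo alternative at C7 would give an oxetane), which is feasible because C6 carries much of the positive charge. C9 is set by the chelate, whose C11 chain shields one carbonyl face and gives the syn (threo) C9/C10 pair; C6 is set by the stereocentre of (R)-3, because oxygen enters anti to the departing silicon (inversion, R-silane to 6S); C7 is set by the suprafacial 1,2-silyl shift in the conformer with C6–H eclipsing the alkene, which leaves silicon trans to pentyl; the pairing (R)-3/(R)-9 therefore leads to the 2,5-trans ring, the arrangement that chelated aldehydes also favour in this annulation, so the two controllers should reinforce each other. The step needs annulation to win over loss of silicon (simple allylation) and the allylsilane to react in preference to the remote C18=C19 alkene: the first is served by the phenyldimethylsilyl group, low temperature, sieves and the absence of external nucleophiles, the second by the β-silicon effect, which makes the allylsilane far more nucleophilic than an unactivated 1-alkene.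

**Step 7**
Reactants: 11 the 3-silyl oxolane
Product: 12 (2S,3R,5R)-5-[(1R)-1-(benzyloxy)dec-9-en-1-yl]-2-pentyloxolan-3-ol
Conditions: t-BuOOH (excess), KH, NMP, 0 °C → rt; then TBAF, 70 °C
Reagents that add atoms: tert-butyl hydroperoxide, CC(C)(C)OO
Why: In this basic, nucleophilic form of the Tamao–Fleming oxidation, phenyl is removed from silicon by fluoride/peroxide anion and C7 migrates from Si to O with retention to give the 7R alcohol; no electrophilic oxidant is present, so the terminal alkene and the benzyl ether should survive.

**Step 8**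
Reactants: 12 the (3R)-oxolan-3-ol; 13 tetradecanoic acid
Product: 14 (2S,3S,5R)-5-[(1R)-1-(benzyloxy)dec-9-en-1-yl]-2-pentyloxolan-3-yl tetradecanoate
Conditions: PPh3, DIAD, toluene, 0 °C → rt
Reagents that add atoms: none
Why: In this Mitsunobu esterification, SN2 displacement of the oxyphosphonium group by tetradecanoate inverts C7 (7R to 7S), which places the acyloxy group cis to pentyl as in the target and acylates the only free hydroxyl, since C10–O is still benzylated.

**Step 9**
Reactants: 14 the benzyl-protected myristate
Product: 15 (2S,3S,5R)-5-[(1R)-1-hydroxydec-9-en-1-yl]-2-pentyloxolan-3-yl tetradecanoate (target)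
Conditions: BCl3·SMe2, CH2Cl2, 0 °C → rt; aq NaHCO3
Reagents that add atoms: none
Why: Lewis-acid debenzylation (chloride attack on the boron-activated benzylic C–O bond) is known to spare isolated alkenes and esters, whereas hydrogenolysis would saturate C18=C19; no stereocentre is touched.

**Compound list**
1 | (E)-oct-2-en-1-ol | CCCCC/C=C/CO | starting material
2 | (E)-oct-2-en-1-yl diethyl phosphate | CCCCC/C=C/COP(=O)(OCC)OCC | intermediate
3 | (R)-dimethyl(oct-1-en-3-yl)(phenyl)silane | C=C[C@@H](CCCCC)[Si](C)(C)c1ccccc1 | intermediate
4 | 8-bromooct-1-ene | C=CCCCCCCBr | starting material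
5 | methyl (R)-glycidate, methyl (2R)-oxirane-2-carboxylate | COC(=O)[C@H]1CO1 | starting material
6 | oct-7-enylmagnesium bromide (not isolated) | C=CCCCCCC[Mg]Br | intermediate
7 | methyl (R)-2-hydroxyundec-10-enoate | C=CCCCCCCC[C@@H](O)C(=O)OC | intermediate
8 | methyl (R)-2-(benzyloxy)undec-10-enoate | C=CCCCCCCC[C@@H](OCc1ccccc1)C(=O)OC | intermediate
9 | (R)-2-(benzyloxy)undec-10-enal | C=CCCCCCCC[C@@H](OCc1ccccc1)C=O | intermediate
10 | stannate-bound β-silyl cation, zwitterion (not isolated) | C=CCCCCCCC[C@@H](OCc1ccccc1)[C@H](O[Sn-](Cl)(Cl)(Cl)Cl)C[CH+][C@@H](CCCCC)[Si](C)(C)c1ccccc1 | intermediate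
11 | {(2S,3R,5R)-5-[(1R)-1-(benzyloxy)dec-9-en-1-yl]-2-pentyloxolan-3-yl}dimethyl(phenyl)silane (2,5-trans; Si trans to pentyl) | C=CCCCCCCC[C@@H](OCc1ccccc1)[C@H]1C[C@@H]([Si](C)(C)c2ccccc2)[C@H](CCCCC)O1 | intermediate
12 | (2S,3R,5R)-5-[(1R)-1-(benzyloxy)dec-9-en-1-yl]-2-pentyloxolan-3-ol (OH trans to pentyl) | C=CCCCCCCC[C@@H](OCc1ccccc1)[C@H]1C[C@@H](O)[C@H](CCCCC)O1 | intermediate
13 | tetradecanoic (myristic) acid | CCCCCCCCCCCCCC(=O)O | starting material
14 | (2S,3S,5R)-5-[(1R)-1-(benzyloxy)dec-9-en-1-yl]-2-pentyloxolan-3-yl tetradecanoate | C=CCCCCCCC[C@@H](OCc1ccccc1)[C@H]1C[C@H](OC(=O)CCCCCCCCCCCCC)[C@H](CCCCC)O1 | intermediate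
15 | (2S,3S,5R)-5-[(1R)-1-hydroxydec-9-en-1-yl]-2-pentyloxolan-3-yl tetradecanoate | C=CCCCCCCC[C@@H](O)[C@H]1C[C@H](OC(=O)CCCCCCCCCCCCC)[C@H](CCCCC)O1 | target

**Step count**
Total steps: 9. Longest linear sequence: 7 (steps 3–9).

**Steps most likely to fail**

Step 6. Three processes could undermine the annulation:
- Chloride may attack silicon in the β-silyl cation before ring closure, which gives simple allylation.
- Reaction may leak through the allylsilane conformer with pentyl inside.
- The 2,5-trans preference may erode.

The fallback sets out from 3 and 9 and returns at 12, by-passing steps 6 and 7. It makes the desilylative pathway the intended one.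
- A TiCl4-chelated Hosomi–Sakurai allylation (CH2Cl2, −78 °C) should give (6E,9R,10R)-10-(benzyloxy)nonadeca-6,18-dien-9-ol F1.
- Shi epoxidation (D-fructose-derived ketone, Oxone, buffered MeCN/DMM, 0 °C) prefers the trans-disubstituted alkene to the terminal one. It should give (2R,3R)-3-(benzyloxy)-1-[(2R,3R)-3-pentyloxiran-2-yl]dodec-11-en-2-ol F2.
- CSA in CH2Cl2 should then close the oxolane by 5-endo opening of the epoxide by the C9 hydroxyl, with inversion at C6, to give 12.

Step 8. Substitution must occur on the ring face syn to the neighbouring pentyl chain with a weakly acidic aliphatic acid. It may be slow, and the activated alcohol may instead eliminate to a dihydrofuran.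

The fallback sets out from 12 and returns at 14. It replaces substitution by an oxidation/reduction inversion.
- Dess–Martin oxidation gives (2S,5R)-5-[(1R)-1-(benzyloxy)dec-9-en-1-yl]-2-pentyloxolan-3-one F3.
- L-Selectride (THF, −78 °C) should attack anti to the adjacent pentyl group and give (2S,3S,5R)-5-[(1R)-1-(benzyloxy)dec-9-en-1-yl]-2-pentyloxolan-3-ol F4.
- Steglich esterification with 13 (EDC, DMAP) then gives 14.

Step 7. Under fluoride, the silanol stage may undergo protiodesilylation. Alternatively, β-elimination of the ring oxygen with ring opening may compete with the C-to-O migration.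

The fallback sets out from 11 and returns at 12. It uses the electrophilic Fleming oxidation and masks the alkene in the same operation.
- Br2 (2.2 equiv, CH2Cl2, 0 °C, dark) adds to C18=C19 and cleaves the Si–phenyl bond by ipso-bromodesilylation.
- AcOOH/AcOH/NaOAc then oxidises the bromosilane with retention. The product is (2S,3R,5R)-5-[(1R)-1-(benzyloxy)-9,10-dibromodecyl]-2-pentyloxolan-3-ol F5, a mixture of epimers at the CHBr carbon.
- Zinc dust (AcOH/EtOH) regenerates the terminal alkene by reductive debromination and gives 12.

**Further compounds**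
F1 | step 6 | (6E,9R,10R)-10-(benzyloxy)nonadeca-6,18-dien-9-ol | C=CCCCCCCC[C@@H](OCc1ccccc1)[C@H](O)C/C=C/CCCCC
F2 | step 6 | (2R,3R)-3-(benzyloxy)-1-[(2R,3R)-3-pentyloxiran-2-yl]dodec-11-en-2-ol | C=CCCCCCCC[C@@H](OCc1ccccc1)[C@H](O)C[C@H]1O[C@@H]1CCCCC
F3 | step 8 | (2S,5R)-5-[(1R)-1-(benzyloxy)dec-9-en-1-yl]-2-pentyloxolan-3-one | C=CCCCCCCC[C@@H](OCc1ccccc1)[C@H]1CC(=O)[C@H](CCCCC)O1
F4 | step 8 | (2S,3S,5R)-5-[(1R)-1-(benzyloxy)dec-9-en-1-yl]-2-pentyloxolan-3-ol | C=CCCCCCCC[C@@H](OCc1ccccc1)[C@H]1C[C@H](O)[C@H](CCCCC)O1
F5 | step 7 | (2S,3R,5R)-5-[(1R)-1-(benzyloxy)-9,10-dibromodecyl]-2-pentyloxolan-3-ol | BrCC(Br)CCCCCCC[C@@H](OCc1ccccc1)[C@H]1C[C@@H](O)[C@H](CCCCC)O1
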